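## The problem

The target is a trans-fused hydroazulene in which a cycloheptene, numbered here C1(CH3)=C2–C3–C4(CH3)–C5(H)–C6(OAr)–C7, shares the C4–C5 bond with a cyclopentane C4–C5–C8(OH)(i-Pr)–C9–C10(OH). With the C4 methyl drawn up (β), the five stereocentres are quaternary C4, H-5 (α), the C6 4-hydroxybenzoate (α), the C8 tertiary hydroxyl (β, isopropyl α) and the C10 hydroxyl (α). C4 has no heteroatom or neighbour that could direct its formation, so it must come from an enantioselective carbon–carbon bond formation, and the remaining centres must then be derived from it and from each other. Two relays are available: the C8 hydroxyl is 1,3-anti to the C6 oxygen and can deliver hydride to a C6 ketone, and C5–H with C8–O corresponds to anti hydration of a C5=C8 alkene through an epoxide; only C10, flanked by the C4 methyl on one face and the C3 methylene on the other, has no clear substrate bias. The sensitive elements are the β-hydroxy ketone relationship between C8–OH and a C6 carbonyl (retro-aldol, dehydration), the tertiary alcohol (ionisation), the C1=C2 alkene (migration, oxidation) and the phenolic ester, which tolerates neither hydride reagents nor strong base. The enabling feature is that the seven-membered ring is a masked cyclohepta-1,4-diene: C1=C2 is present as such and the C6 oxygen can be carried as a C5=C6 enol ether, with quaternary C4 at a diene terminus. This is the retron of a vinylcarbenoid [4+3] annulation (cyclopropanation, then divinylcyclopropane Cope rearrangement), which forms C1–C7 and C3–C4, closes the ring and sets C4 in one operation.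

## Retrosynthesis

**Ester and silyl groups (29 ⇒ 28 ⇒ 26 + 27).** The C6–O acyl bond and both O–Si bonds are cut first. An aroyl ester would not survive the hydride steps that make the C1 methyl, so acylation cannot come earlier. Diol 26 and the commercial acid 27 are much simpler than 29. The forward reaction must acylate the secondary C6–OH beside the free tertiary C8–OH.

**C1 methyl (26 ⇒ 24 ⇒ 23).** Only C–O bonds are cut: the methyl comes from the ester that the carbenoid needs as its acceptor group. The ester is kept through the ketone and epoxide chemistry because it deactivates C1=C2 towards the oxidant of step 12. The forward steps must reduce the enoate 1,2 and remove the primary allylic oxygen without moving the alkene.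

**C6 carbinol (23 ⇒ 22).** The C6–H bond is cut back to a ketone. An external hydride would approach anti to the angular methyl and give the wrong epimer. Delivery from the C8 β-hydroxyl gives the required 1,3-anti diol, so the tertiary alcohol must be in place and free first.

**C5–H and C8–O (22 ⇒ 19 ⇒ 18 ⇒ 17).** These two bonds amount to anti hydration of a C5=C8 enone. Direct conjugate hydroxylation is not feasible on a tetrasubstituted enone, and reductive opening of an epoxy ketone would leave C5 to an uncontrolled protonation. Instead the C6 ketone of 17 is reduced to the β-alcohol 18, which directs epoxidation to the β face (19). A 1,2-hydride shift from C6 to C5 then places H-5 α with inversion and regenerates the C6 ketone (22). The C6 carbinol is thus a temporary relay; the forward shift must break the C5–O and not the C8–O epoxide bond.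

**Isopropyl group (17 ⇒ 15).** The C8–C(i-Pr) bond is cut by a Stork–Danheiser transposition. The vinylogous ester of 15 is both the electrophile at C8 and the latent C6 ketone, so no separate unmasking step is needed. C8 becomes sp2, so the face of addition does not matter.

**C10 oxygen (15 ⇒ 14 ⇒ 12 ⇒ 10).** The C10–O bond is cut back to a C9=C10 enone. C10 is β to the C8 ketone and unactivated afterwards, so the oxygen must go in before step 10. Because the substrate offers no facial bias, a chiral copper–boryl catalyst is asked to choose the α face.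

**Seven-membered ring and C4 (10 ⇒ 4 + 8).** C1–C7 and C3–C4 are cut together. This removes the ring and the only stereocentre of 10 and leaves an achiral ethoxydiene 4 and vinyldiazoacetate 8. The product already has the C6 oxygen, the C8 carbonyl and the C1 carbon differentiated. The forward reaction must cyclopropanate the ethoxyvinyl group enantioselectively and rearrange through a boat at a fully substituted terminus.

**The partners (4 ⇒ 2 + 3, 2 ⇒ 1; 8 ⇒ 7 ⇒ 6 ⇒ 5).** The C2–C(vinyl) bond of 4 is a Stille bond between iodoenone 2 (from enone 1) and stannane 3. Diazoester 8 comes from methyl acetoacetate 5 by diazo transfer, reduction and dehydration.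

## Roads not taken

**Alternative 1:** The cut is C4–C10 and C5–C8 on a preformed seven-membered ring. A chiral N-heterocyclic carbene–copper catalyst (from Cu(OTf)2 and an imidazolinium salt) would add a 1-(trimethylsilyl)vinyl group from an aluminium reagent to C4 of 3,6-dimethylcyclohepta-2,5-dien-1-one A1. The enolate would be trapped at C5 by isobutyraldehyde A2 to give the aldol A3.
- Merits: the quaternary centre comes from a catalytic asymmetric conjugate addition that is well established on β-substituted cyclic enones, including seven-membered ones. The C4/C5 trans pair is set at once, and the C1 methyl is present in A1 from the start.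
- Weak points: A1 is a skipped dienone whose C7 methylene, flanked by carbonyl and alkene, invites enolisation and drift into conjugation. The aldol trap next to a new quaternary centre is less secure than the addition, because A2 is branched and enolisable. No ring closes: from A3, C9 must still be joined to C8, which means converting the vinylsilane into a methyl ketone at C10, oxidising C8 and an aldol closure with no control at C8.
- Comparison: for enantiocontrol at C4 this road is probably better founded than step 6. The chosen plan offers in return ring closure and C4 in one step, and C6 and C8 already differentiated in 10.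

**Alternative 2:** The cut is C4–C5, traced to a decalin in which C4 is bonded to C6. A Diels–Alder reaction of thymoquinone A4 with isoprene A5 would lead, after redox and protecting-group work, to the hydroxy mesylate A6. Its C6 alkoxide (KOt-Bu or Et2AlCl) would push the antiperiplanar C4–C6 bond to C5 as the mesylate leaves, giving ketone A7.
- Merits: all fifteen carbons come from A4 and A5, two commodity chemicals, in one cycloaddition. The 1,2-shift is stereospecific, so H-5 is set as reliably as in step 13 here. A7 is the same kind of C6 ketone as 22 and could use the same directed reduction.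
- Weak points: the cycloaddition of A5 must choose the methyl-bearing alkene of A4, the right orientation and one enantiomer. A6 needs four contiguous stereocentres, two of them tertiary carbinols, on a flexible cis-decalin. The mesylate must be equatorial so that the ring bond C6–C4, not C6–C7, migrates, and epoxide closure or elimination compete.
- Comparison: this road is better in raw-material cost and equal in how C5 is set. The chosen plan has absolute control by catalysis at the ring-forming step and less functional-group work on a crowded decalin.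

**Alternative 3:** The cut is C6–C7. Tin–lithium exchange (n-BuLi) on the stannyl tetrahydropyran A8 would give an α-alkoxy carbanion that bonds to the isopropenyl CH2 while the O–C2 bond breaks (Wittig–Still [2,3] shift), giving A9.
- Merits: one step forms the carbocycle, the C6 carbinol and the C1=C2 alkene with its methyl. A9 is only acylation and desilylation from the target, a shorter end-game than the chosen route's, with no oxidation-state changes at C1 or C6.
- Weak points: A8 already contains C4, C5, C8 and C10, so the hardest part (a quaternary carbon between two oxygenated ring carbons) is moved upstream unsolved. The C6 stannane of A8 must be made with a defined configuration, and [1,2] shift and proton transfer compete with the ring-expanding [2,3] shift.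
- Comparison: this road wins on the last steps. The chosen plan makes C4 and the ring early from achiral five-carbon pieces and is shorter overall.

Key step: step 6

Assumption: the sense of induction of Rh2(S-DOSP)4 in step 6 is assigned by analogy with simpler substrates and has not been derived for these substrates. If it proves opposite, the antipodal catalyst is used and nothing else changes. The copper–QuinoxP* boryl complex in step 8 is defined as the enantiomer that leads to alcohol 14.

In the names below, α and β refer to the hydroazulene drawn with the C4 (8a) methyl up (β); locants C1–C10 are those defined in the first section.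

## Route

Step 1
Reactants: 1 3-methylcyclopent-2-en-1-one
Product: 2 2-iodo-3-methylcyclopent-2-en-1-one
Conditions: I2, pyridine, CH2Cl2, 0 °C to rt
Reagents that add atoms: iodine, [I][I]
Why: Addition–elimination α-iodination of an enone: pyridine adds conjugately, the enolate is iodinated at C2 and pyridine is expelled. The β-methyl group slows the sequence but does not block it.

Step 2
Reactants: 2 2-iodo-3-methylcyclopent-2-en-1-one; 3 tributyl(1-ethoxyvinyl)stannane
Product: 4 2-(1-ethoxyvinyl)-3-methylcyclopent-2-en-1-one
Conditions: Pd(PPh3)4 (zerovalent palladium, 5 mol %), CuI (10 mol %), DMF, 50 °C; Et3N-treated silica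
Reagents that add atoms: none
Why: Stille coupling of an α-iodoenone with an α-alkoxyvinylstannane; copper iodide speeds transmetallation at the hindered vinyl iodide. Neutral conditions and base-washed silica keep the enol ether intact.

Step 3
Reactants: 5 methyl acetoacetate
Product: 6 methyl 2-diazo-3-oxobutanoate
Conditions: 4-AcNHC6H4SO2N3, Et3N, MeCN, 0 °C to rt
Reagents that add atoms: 4-acetamidobenzenesulfonyl azide, CC(=O)Nc1ccc(cc1)S(=O)(=O)N=[N+]=[N-]
Why: Regitz diazo transfer to the activated methylene of a 1,3-dicarbonyl compound.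

Step 4
Reactants: 6 methyl 2-diazo-3-oxobutanoate
Product: 7 methyl 2-diazo-3-hydroxybutanoate (racemic)
Conditions: NaBH4, MeOH, 0 °C
Reagents that add atoms: none
Why: Borohydride reduces the ketone; the diazo ester is inert at this temperature. The carbinol centre is lost in step 5, so its configuration is irrelevant.

Step 5
Reactants: 7 methyl 2-diazo-3-hydroxybutanoate
Product: 8 methyl 2-diazobut-3-enoate
Conditions: POCl3, Et3N, CH2Cl2, 0 °C; used at once as a pentane solution
Reagents that add atoms: none
Why: Dehydration through the dichlorophosphate with elimination towards the methyl group. The vinyldiazoacetate is used immediately because it cyclises to a pyrazole on standing.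

Step 6
Reactants: 4 2-(1-ethoxyvinyl)-3-methylcyclopent-2-en-1-one; 8 methyl 2-diazobut-3-enoate
Product: 10 methyl (8aR)-4-ethoxy-8a-methyl-3-oxo-1,2,3,5,8,8a-hexahydroazulene-6-carboxylate, via cis-divinylcyclopropane 9 (not isolated)
Conditions: Rh2(S-DOSP)4 [dirhodium tetrakis((S)-N-(4-dodecylbenzenesulfonyl)prolinate)] (1 mol %), hexanes, −40 °C, slow addition of 8; then PhMe, 100 °C
Reagents that add atoms: none
Why: The catalyst decomposes 8 with loss of N2 to a donor/acceptor rhodium vinylcarbenoid, which adds to the unsubstituted terminus of the ethoxyvinyl group of 4 and forms C1–C7 in a cyclopropane whose vinyl and cyclopentenyl groups are cis (9). This cis-divinylcyclopropane then undergoes a [3,3] Cope shift through a boat transition state, forming C3–C4 at the methyl-bearing ring carbon and breaking the C1–C6 cyclopropane bond; the seven-membered ring is thus closed by sigmatropic ring expansion, a formal [4+3] annulation. The closest known reaction type is the tandem cyclopropanation/Cope rearrangement of vinyldiazoacetates with oxygenated dienes under catalysis by chiral dirhodium prolinates such as Rh2(S-DOSP)4. The only new stereocentre, C4, is controlled by the catalyst: the prolinate ligands fix the absolute configuration of the cyclopropane and the boat geometry relays it stereospecifically to C4. The step needs attack at the enol ether rather than the enone (secured by the electron-poor, tetrasubstituted ring alkene), attack at the carbenoid carbon rather than its vinylogous terminus (favoured by the hydrocarbon solvent) and the cis arrangement of the two alkenyl groups (the usual outcome with dienes). The methyl group at the diene terminus points towards the cyclopropane methylene in the boat, so heating is expected to be needed; release of ring strain and the conjugation gained in the vinylogous ester drive the step.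

Step 7
Reactants: 10 methyl (8aR)-4-ethoxy-8a-methyl-3-oxo-1,2,3,5,8,8a-hexahydroazulene-6-carboxylate
Product: 12 methyl (8aS)-4-ethoxy-8a-methyl-3-oxo-3,5,8,8a-tetrahydroazulene-6-carboxylate (C9=C10 dienone), via trimethylsilyl dienol ether 11 (not isolated)
Conditions: LiN(i-Pr)2, Me3SiCl, THF, −78 °C; then Pd(OAc)2 (divalent palladium, 1.1 equiv), MeCN, rt
Reagents that add atoms: none
Why: Saegusa–Ito dehydrogenation: kinetic deprotonation of a vinylogous ester occurs at the α′ carbon (C9), and the silyl enol ether is oxidised through an oxa-π-allylpalladium species and β-hydride elimination. No stereocentre is touched.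

Step 8
Reactants: 12 methyl (8aS)-4-ethoxy-8a-methyl-3-oxo-3,5,8,8a-tetrahydroazulene-6-carboxylate
Product: 14 methyl 4-ethoxy-1α-hydroxy-8aβ-methyl-3-oxo-1,2,3,5,8,8a-hexahydroazulene-6-carboxylate (C10–OH α), via C10 pinacol boronate 13 (not isolated)
Conditions: CuCl (5 mol %), QuinoxP* [2,3-bis(tert-butylmethylphosphino)quinoxaline] of the handedness required for 13, NaOt-Bu (10 mol %), B2pin2, MeOH, THF, 0 °C; then NaBO3·4H2O, THF/H2O, rt
Reagents that add atoms: sodium perborate, [Na+].[Na+].O[B-]1(O)OO[B-](O)(O)OO1
Why: Copper-catalysed conjugate borylation takes the strained cyclopentenone in preference to the α-substituted enoate, and C–B oxidation proceeds with retention. The two faces of C10 are sterically almost equal, so the chiral copper–boryl complex is expected to decide the facial sense and place boron, then oxygen, on the α face; the type is known for cyclic enones, including ones with a quaternary γ-carbon.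

Step 9
Reactants: 14 methyl 4-ethoxy-1α-hydroxy-8aβ-methyl-3-oxo-1,2,3,5,8,8a-hexahydroazulene-6-carboxylate
Product: 15 methyl 1α-(tert-butyldimethylsilyloxy)-4-ethoxy-8aβ-methyl-3-oxo-1,2,3,5,8,8a-hexahydroazulene-6-carboxylate
Conditions: t-BuMe2SiOTf, 2,6-lutidine, CH2Cl2, −78 to 0 °C
Reagents that add atoms: tert-butyldimethylsilyl triflate, CC(C)(C)[Si](C)(C)OS(=O)(=O)C(F)(F)F
Why: Silyl triflate silylation of a hindered secondary alcohol under non-nucleophilic base. The ether guards against β-elimination and against the later oxidant.

Step 10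
Reactants: 15 methyl 1α-(tert-butyldimethylsilyloxy)-4-ethoxy-8aβ-methyl-3-oxo-1,2,3,5,8,8a-hexahydroazulene-6-carboxylate
Product: 17 methyl 1α-(tert-butyldimethylsilyloxy)-3-isopropyl-8aβ-methyl-4-oxo-1,2,4,5,8,8a-hexahydroazulene-6-carboxylate (C6 ketone; C5=C8 enone), via C8 tertiary allylic alcohol 16 (not isolated)
Conditions: i-PrMgCl, CeCl3, THF, −78 °C; then 1 M HCl, THF, 0 °C
Reagents that add atoms: isopropylmagnesium chloride, CC(C)[Mg]Cl; water, O
Why: Stork–Danheiser transposition: the weakly basic organocerium reagent adds 1,2 to the vinylogous ester carbonyl faster than it enolises C9 or attacks the enoate. Acid then ionises the tertiary allylic alcohol, water adds at C6 and ethanol is lost; C8 becomes sp2, so the face of addition is irrelevant.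

Step 11
Reactants: 17 methyl 1α-(tert-butyldimethylsilyloxy)-3-isopropyl-8aβ-methyl-4-oxo-1,2,4,5,8,8a-hexahydroazulene-6-carboxylate
Product: 18 methyl 1α-(tert-butyldimethylsilyloxy)-4β-hydroxy-3-isopropyl-8aβ-methyl-1,2,4,5,8,8a-hexahydroazulene-6-carboxylate (C6–OH β)
Conditions: (S)-2-methyl-CBS-oxazaborolidine (20 mol %), catecholborane, PhMe, −78 to −40 °C
Reagents that add atoms: none
Why: Corey–Bakshi–Shibata reduction under reagent control: the tetrasubstituted alkenyl carbon C5 is the large group and the C7 methylene the small one, so the (S)-catalyst delivers hydride to the α face of C6 and gives the β-carbinol. Catecholborane at low temperature leaves the enoate alone.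

Step 12
Reactants: 18 methyl 1α-(tert-butyldimethylsilyloxy)-4β-hydroxy-3-isopropyl-8aβ-methyl-1,2,4,5,8,8a-hexahydroazulene-6-carboxylate
Product: 19 methyl 1α-(tert-butyldimethylsilyloxy)-3β,3aβ-epoxy-4β-hydroxy-3-isopropyl-8aβ-methyl-1,2,3,3a,4,5,8,8a-octahydroazulene-6-carboxylate (C5–C8 β-epoxide)
Conditions: VO(acac)2 (5 mol %), t-BuOOH, CH2Cl2, 0 °C to rt
Reagents that add atoms: tert-butyl hydroperoxide, CC(C)(C)OO
Why: Vanadium-catalysed hydroxyl-directed epoxidation: the C6 alkoxide binds the vanadium peroxide and delivers oxygen to the syn (β) face of the electron-rich C5=C8 alkene, setting the C8 oxygen β. The electron-poor C1=C2 enoate does not react.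

Step 13
Reactants: 19 methyl 1α-(tert-butyldimethylsilyloxy)-3β,3aβ-epoxy-4β-hydroxy-3-isopropyl-8aβ-methyl-1,2,3,3a,4,5,8,8a-octahydroazulene-6-carboxylate
Product: 22 methyl 1α-(tert-butyldimethylsilyloxy)-3β-hydroxy-3α-isopropyl-8aβ-methyl-4-oxo-1,2,3,3aα,4,5,8,8a-octahydroazulene-6-carboxylate (H-5 α; trans-fused), via C6 O-trimethylsilyl epoxide 20 (not isolated), via C8 O-trimethylsilyl ketone 21 (not isolated)
Conditions: Me3SiOTf (2.5 equiv), i-Pr2NEt, CH2Cl2, −78 to −40 °C; then citric acid, MeOH, 0 °C
Reagents that add atoms: none
Why: Semipinacol rearrangement of a 2,3-epoxy alcohol silyl ether with 1,2-hydride shift (the non-aldol aldol process): the silyl triflate activates the epoxide, and the C6 hydrogen, antiperiplanar to the C5–O bond, migrates to C5 with inversion while the silyloxy lone pair forms the C6 carbonyl. H-5 therefore enters on the α face, trans to the retained C8 β-oxygen, and mild methanolysis removes the tertiary trimethylsilyl ether.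

Step 14
Reactants: 22 methyl 1α-(tert-butyldimethylsilyloxy)-3β-hydroxy-3α-isopropyl-8aβ-methyl-4-oxo-1,2,3,3aα,4,5,8,8a-octahydroazulene-6-carboxylate
Product: 23 methyl 1α-(tert-butyldimethylsilyloxy)-3β,4α-dihydroxy-3α-isopropyl-8aβ-methyl-1,2,3,3aα,4,5,8,8a-octahydroazulene-6-carboxylate (C6–OH α)
Conditions: Me4NBH(OAc)3, MeCN/AcOH, −30 °C
Reagents that add atoms: none
Why: Evans–Saksena directed reduction: the acetoxyborohydride bound to the C8 β-hydroxyl delivers hydride to the β face of C6 through a six-membered transition state, giving the 1,3-anti diol. The acidic medium avoids retro-aldol cleavage of the β-hydroxy ketone.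

Step 15
Reactants: 23 methyl 1α-(tert-butyldimethylsilyloxy)-3β,4α-dihydroxy-3α-isopropyl-8aβ-methyl-1,2,3,3aα,4,5,8,8a-octahydroazulene-6-carboxylate
Product: 24 1α-(tert-butyldimethylsilyloxy)-6-(hydroxymethyl)-3α-isopropyl-8aβ-methyl-1,2,3,3aα,4,5,8,8a-octahydroazulene-3β,4α-diol
Conditions: i-Bu2AlH (excess), CH2Cl2, −78 to 0 °C; aq. potassium sodium tartrate
Reagents that add atoms: none
Why: 1,2-Reduction of an α,β-unsaturated ester to the allylic alcohol. The free hydroxyls are carried as aluminium alkoxides and the silyl ether is inert.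

Step 16
Reactants: 24 1α-(tert-butyldimethylsilyloxy)-6-(hydroxymethyl)-3α-isopropyl-8aβ-methyl-1,2,3,3aα,4,5,8,8a-octahydroazulene-3β,4α-diol
Product: 26 1α-(tert-butyldimethylsilyloxy)-3α-isopropyl-6,8aβ-dimethyl-1,2,3,3aα,4,5,8,8a-octahydroazulene-3β,4α-diol, via primary allylic mesylate 25 (not isolated)
Conditions: MsCl (1.05 equiv), 2,4,6-collidine, CH2Cl2, −20 °C; then LiEt3BH, THF, −78 to 0 °C
Reagents that add atoms: none
Why: Selective sulfonylation of the primary allylic hydroxyl over the hindered secondary and tertiary ones, then direct SN2 displacement by triethylborohydride. Attack at the unhindered CH2 leaves the C1=C2 alkene in place.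

Step 17
Reactants: 26 1α-(tert-butyldimethylsilyloxy)-3α-isopropyl-6,8aβ-dimethyl-1,2,3,3aα,4,5,8,8a-octahydroazulene-3β,4α-diol; 27 4-(tert-butyldimethylsilyloxy)benzoic acid
Product: 28 1α-(tert-butyldimethylsilyloxy)-3β-hydroxy-3α-isopropyl-6,8aβ-dimethyl-1,2,3,3aα,4,5,8,8a-octahydroazulen-4α-yl 4-(tert-butyldimethylsilyloxy)benzoate
Conditions: DCC, DMAP, CH2Cl2, rt
Reagents that add atoms: none
Why: Steglich esterification: only the secondary C6 hydroxyl is acylated, the tertiary C8 hydroxyl being unreactive and C10 protected.

Step 18
Reactants: 28 1α-(tert-butyldimethylsilyloxy)-3β-hydroxy-3α-isopropyl-6,8aβ-dimethyl-1,2,3,3aα,4,5,8,8a-octahydroazulen-4α-yl 4-(tert-butyldimethylsilyloxy)benzoate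
Product: 29 1α,3β-dihydroxy-3α-isopropyl-6,8aβ-dimethyl-1,2,3,3aα,4,5,8,8a-octahydroazulen-4α-yl 4-hydroxybenzoate
Conditions: HF·pyridine, pyridine, THF, 0 °C to rt
Reagents that add atoms: none
Why: Fluoride cleaves the aryl and the secondary alkyl silyl ether together. The buffered, non-basic medium avoids phenoxide-mediated ester cleavage and ionisation of the tertiary alcohol.

## Compound list

1 | 3-methylcyclopent-2-en-1-one | CC1=CC(=O)CC1 | starting material
2 | 2-iodo-3-methylcyclopent-2-en-1-one | CC1=C(I)C(=O)CC1 | intermediate
3 | tributyl(1-ethoxyvinyl)stannane | CCOC(=C)[Sn](CCCC)(CCCC)CCCC | starting material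
4 | 2-(1-ethoxyvinyl)-3-methylcyclopent-2-en-1-one | C=C(OCC)C1=C(C)CCC1=O | intermediate
5 | methyl acetoacetate | COC(=O)CC(C)=O | starting material
6 | methyl 2-diazo-3-oxobutanoate | COC(=O)C(=[N+]=[N-])C(C)=O | intermediate
7 | methyl 2-diazo-3-hydroxybutanoate (racemic) | COC(=O)C(=[N+]=[N-])C(C)O | intermediate
8 | methyl 2-diazobut-3-enoate | C=CC(=[N+]=[N-])C(=O)OC | intermediate
9 | methyl (1S,2R)-2-ethoxy-2-(2-methyl-5-oxocyclopent-1-en-1-yl)-1-vinylcyclopropane-1-carboxylate (vinyl and cyclopentenyl cis) | COC(=O)[C@]1(C=C)C[C@@]1(OCC)C1=C(C)CCC1=O | intermediate (not isolated)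
10 | methyl (8aR)-4-ethoxy-8a-methyl-3-oxo-1,2,3,5,8,8a-hexahydroazulene-6-carboxylate | COC(=O)C1=CC[C@@]2(C)CCC(=O)C2=C(OCC)C1 | intermediate
11 | C8 trimethylsilyl dienol ether of 10 (C8=C9) | COC(=O)C1=CC[C@@]2(C)CC=C(O[Si](C)(C)C)C2=C(OCC)C1 | intermediate (not isolated)
12 | methyl (8aS)-4-ethoxy-8a-methyl-3-oxo-3,5,8,8a-tetrahydroazulene-6-carboxylate (C9=C10 dienone) | COC(=O)C1=CC[C@@]2(C)C=CC(=O)C2=C(OCC)C1 | intermediate
13 | C10α pinacol boronate of 10 | COC(=O)C1=CC[C@@]2(C)[C@@H](B3OC(C)(C)C(C)(C)O3)CC(=O)C2=C(OCC)C1 | intermediate (not isolated)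
14 | methyl 4-ethoxy-1α-hydroxy-8aβ-methyl-3-oxo-1,2,3,5,8,8a-hexahydroazulene-6-carboxylate | COC(=O)C1=CC[C@@]2(C)[C@@H](O)CC(=O)C2=C(OCC)C1 | intermediate
15 | methyl 1α-(tert-butyldimethylsilyloxy)-4-ethoxy-8aβ-methyl-3-oxo-1,2,3,5,8,8a-hexahydroazulene-6-carboxylate | COC(=O)C1=CC[C@@]2(C)[C@@H](O[Si](C)(C)C(C)(C)C)CC(=O)C2=C(OCC)C1 | intermediate
16 | methyl 1α-(tert-butyldimethylsilyloxy)-4-ethoxy-3-hydroxy-3-isopropyl-8aβ-methyl-1,2,3,5,8,8a-hexahydroazulene-6-carboxylate (C8 epimers) | COC(=O)C1=CC[C@@]2(C)[C@@H](O[Si](C)(C)C(C)(C)C)CC(O)(C(C)C)C2=C(OCC)C1 | intermediate (not isolated)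
17 | methyl 1α-(tert-butyldimethylsilyloxy)-3-isopropyl-8aβ-methyl-4-oxo-1,2,4,5,8,8a-hexahydroazulene-6-carboxylate | COC(=O)C1=CC[C@@]2(C)[C@@H](O[Si](C)(C)C(C)(C)C)CC(C(C)C)=C2C(=O)C1 | intermediate
18 | methyl 1α-(tert-butyldimethylsilyloxy)-4β-hydroxy-3-isopropyl-8aβ-methyl-1,2,4,5,8,8a-hexahydroazulene-6-carboxylate | COC(=O)C1=CC[C@@]2(C)[C@@H](O[Si](C)(C)C(C)(C)C)CC(C(C)C)=C2[C@H](O)C1 | intermediate
19 | methyl 1α-(tert-butyldimethylsilyloxy)-3β,3aβ-epoxy-4β-hydroxy-3-isopropyl-8aβ-methyl-1,2,3,3a,4,5,8,8a-octahydroazulene-6-carboxylate | COC(=O)C1=CC[C@@]2(C)[C@@H](O[Si](C)(C)C(C)(C)C)C[C@]3(C(C)C)O[C@]23[C@H](O)C1 | intermediate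
20 | C6 O-trimethylsilyl ether of 19 | COC(=O)C1=CC[C@@]2(C)[C@@H](O[Si](C)(C)C(C)(C)C)C[C@]3(C(C)C)O[C@]23[C@H](O[Si](C)(C)C)C1 | intermediate (not isolated)
21 | C8 O-trimethylsilyl ether of 22 | COC(=O)C1=CC[C@@]2(C)[C@@H](O[Si](C)(C)C(C)(C)C)C[C@@](O[Si](C)(C)C)(C(C)C)[C@@H]2C(=O)C1 | intermediate (not isolated)
22 | methyl 1α-(tert-butyldimethylsilyloxy)-3β-hydroxy-3α-isopropyl-8aβ-methyl-4-oxo-1,2,3,3aα,4,5,8,8a-octahydroazulene-6-carboxylate | COC(=O)C1=CC[C@@]2(C)[C@@H](O[Si](C)(C)C(C)(C)C)C[C@@](O)(C(C)C)[C@@H]2C(=O)C1 | intermediate
23 | methyl 1α-(tert-butyldimethylsilyloxy)-3β,4α-dihydroxy-3α-isopropyl-8aβ-methyl-1,2,3,3aα,4,5,8,8a-octahydroazulene-6-carboxylate | COC(=O)C1=CC[C@@]2(C)[C@@H](O[Si](C)(C)C(C)(C)C)C[C@@](O)(C(C)C)[C@@H]2[C@@H](O)C1 | intermediate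
24 | 1α-(tert-butyldimethylsilyloxy)-6-(hydroxymethyl)-3α-isopropyl-8aβ-methyl-1,2,3,3aα,4,5,8,8a-octahydroazulene-3β,4α-diol | OCC1=CC[C@@]2(C)[C@@H](O[Si](C)(C)C(C)(C)C)C[C@@](O)(C(C)C)[C@@H]2[C@@H](O)C1 | intermediate
25 | primary allylic methanesulfonate of 24 | CS(=O)(=O)OCC1=CC[C@@]2(C)[C@@H](O[Si](C)(C)C(C)(C)C)C[C@@](O)(C(C)C)[C@@H]2[C@@H](O)C1 | intermediate (not isolated)
26 | 1α-(tert-butyldimethylsilyloxy)-3α-isopropyl-6,8aβ-dimethyl-1,2,3,3aα,4,5,8,8a-octahydroazulene-3β,4α-diol | CC1=CC[C@@]2(C)[C@@H](O[Si](C)(C)C(C)(C)C)C[C@@](O)(C(C)C)[C@@H]2[C@@H](O)C1 | intermediate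
27 | 4-(tert-butyldimethylsilyloxy)benzoic acid | CC(C)(C)[Si](C)(C)Oc1ccc(cc1)C(O)=O | starting material
28 | 1α-(tert-butyldimethylsilyloxy)-3β-hydroxy-3α-isopropyl-6,8aβ-dimethyl-1,2,3,3aα,4,5,8,8a-octahydroazulen-4α-yl 4-(tert-butyldimethylsilyloxy)benzoate | CC1=CC[C@@]2(C)[C@@H](O[Si](C)(C)C(C)(C)C)C[C@@](O)(C(C)C)[C@@H]2[C@@H](OC(=O)c3ccc(O[Si](C)(C)C(C)(C)C)cc3)C1 | intermediate
29 | 1α,3β-dihydroxy-3α-isopropyl-6,8aβ-dimethyl-1,2,3,3aα,4,5,8,8a-octahydroazulen-4α-yl 4-hydroxybenzoate | CC1=CC[C@@]2(C)[C@@H](O)C[C@@](O)(C(C)C)[C@@H]2[C@@H](OC(=O)c3ccc(O)cc3)C1 | target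

## Step count

Total: 18 steps. Longest linear sequence: 16 steps (steps 3–18, from methyl acetoacetate 5); the branch from 1 is 15 steps.

## Least certain steps

**Step 6 (key step).** Three processes can go wrong. The enol ether may attack the vinylogous terminus of the unsubstituted vinylcarbenoid. The ethoxyvinyl group may be cyclopropanated with the cyclopentenyl group trans to the vinyl group; such a cyclopropane rearranges only after opening of the push–pull ring, which erases the catalyst-derived configuration. The Cope shift is also slowed by the methyl group pointing into the boat. The fallback moves the source of asymmetry from the catalyst to an auxiliary and uses a small achiral dirhodium carboxylate, which favours attack at the carbenoid carbon. It sets out from 4 and returns at 10. But-3-enoic acid is esterified with (S)-pantolactone (DCC, cat. DMAP) to the ester F1. Diazo transfer (4-acetamidobenzenesulfonyl azide, DBU) gives the vinyldiazoacetate F2. With Rh2(O2CC7H15)4 (dirhodium tetraoctanoate) in pentane, F2 and 4 give the cyclopropane F3 and, on heating, the cycloadduct F4. Methanolysis (K2CO3, MeOH) exchanges the auxiliary for methyl and gives 10.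

**Step 13.** The other epoxide bond (C8–O) may ionise, with proton loss towards C9 or the isopropyl group giving an allylic silyl ether. The new C6 ketone may also be silylated at C7, which is flanked by the ketone and the enoate alkene, with drift of C1=C2 into conjugation. The fallback fixes the regiochemistry through a ketyl; it sets out from 19 and returns at 22. Dess–Martin oxidation gives the epoxy ketone F5. SmI2 in THF/MeOH at −90 °C cleaves the C5–O bond α to the carbonyl and gives 22. If protonation of the samarium enolate gives the cis-fused C5 epimer F6, brief treatment with DBU is expected to epimerise it to 22, in which C6 lies trans to the isopropyl group.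

**Step 8.** Facial discrimination at C10 may be weak, because methyl and C3 methylene shield the two faces about equally and the ligand must do all the work. Borylation of the enoate and elimination of the β-hydroxy ketone during oxidation are lesser risks. The fallback replaces selection by separation and recycling; it sets out from 12 and returns at 14. The borylation is run without regard to selectivity. 14 is separated by chromatography from its C10 epimer F7. F7 is treated with MsCl/Et3N, and its mesylate F8 eliminates in the flask to regenerate 12, which is resubmitted.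

**Step 10.** The organometallic may enolise the C8 ketone at C9 with loss of the β-silyloxy group, reduce the ketone by β-hydride transfer, or attack the enoate. The fallback uses an sp2 nucleophile with no β-hydrogen and adds a hydrogenation; it sets out from 15 and returns at 17. 2-Propenylmagnesium bromide/CeCl3 gives the tertiary alcohol F9, which on acid work-up transposes to the isopropenyl dienone F10. H2 with RhCl(PPh3)3 in benzene saturates only the 1,1-disubstituted alkene and gives 17.

**Step 16.** Hydride may be delivered with allylic transposition (exocyclic methylene), the C6 hydroxyl may also be sulfonylated, or a C6 alkoxide may displace the allylic leaving group. The fallback changes the mechanism to a π-allylpalladium hydride reduction; it sets out from 24 and returns at 26. Selective acetylation of the primary hydroxyl (Ac2O, 2,4,6-collidine, −20 °C) gives the acetate F11. Pd(PPh3)4 (zerovalent palladium) with LiEt3BH in THF delivers hydride to the less substituted allyl terminus and gives 26.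

## Further compounds

F1 | step 6 | (3S)-4,4-dimethyl-2-oxooxolan-3-yl but-3-enoate | C=CCC(=O)O[C@@H]1C(=O)OCC1(C)C
F2 | step 6 | (3S)-4,4-dimethyl-2-oxooxolan-3-yl 2-diazobut-3-enoate | C=CC(=[N+]=[N-])C(=O)O[C@@H]1C(=O)OCC1(C)C
F3 | step 6 | (3S)-4,4-dimethyl-2-oxooxolan-3-yl (1S,2R)-2-ethoxy-2-(2-methyl-5-oxocyclopent-1-en-1-yl)-1-vinylcyclopropane-1-carboxylate (not isolated) | O=C(O[C@@H]3C(=O)OCC3(C)C)[C@]1(C=C)C[C@@]1(OCC)C1=C(C)CCC1=O
F4 | step 6 | (3S)-4,4-dimethyl-2-oxooxolan-3-yl (8aR)-4-ethoxy-8a-methyl-3-oxo-1,2,3,5,8,8a-hexahydroazulene-6-carboxylate | O=C(O[C@@H]3C(=O)OCC3(C)C)C1=CC[C@@]2(C)CCC(=O)C2=C(OCC)C1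
F5 | step 13 | methyl 1α-(tert-butyldimethylsilyloxy)-3β,3aβ-epoxy-3-isopropyl-8aβ-methyl-4-oxo-1,2,3,3a,4,5,8,8a-octahydroazulene-6-carboxylate | COC(=O)C1=CC[C@@]2(C)[C@@H](O[Si](C)(C)C(C)(C)C)C[C@]3(C(C)C)O[C@]23C(=O)C1
F6 | step 13 | C5 epimer of 22 (H-5 β; cis-fused) | COC(=O)C1=CC[C@@]2(C)[C@@H](O[Si](C)(C)C(C)(C)C)C[C@@](O)(C(C)C)[C@H]2C(=O)C1
F7 | step 8 | C10 epimer of 14 (C10–OH β) | COC(=O)C1=CC[C@@]2(C)[C@H](O)CC(=O)C2=C(OCC)C1
F8 | step 8 | C10 methanesulfonate of F7 (not isolated) | COC(=O)C1=CC[C@@]2(C)[C@H](OS(C)(=O)=O)CC(=O)C2=C(OCC)C1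
F9 | step 10 | methyl 1α-(tert-butyldimethylsilyloxy)-4-ethoxy-3-hydroxy-8aβ-methyl-3-(prop-1-en-2-yl)-1,2,3,5,8,8a-hexahydroazulene-6-carboxylate (C8 epimers; not isolated) | COC(=O)C1=CC[C@@]2(C)[C@@H](O[Si](C)(C)C(C)(C)C)CC(O)(C(C)=C)C2=C(OCC)C1
F10 | step 10 | methyl 1α-(tert-butyldimethylsilyloxy)-8aβ-methyl-4-oxo-3-(prop-1-en-2-yl)-1,2,4,5,8,8a-hexahydroazulene-6-carboxylate | COC(=O)C1=CC[C@@]2(C)[C@@H](O[Si](C)(C)C(C)(C)C)CC(C(C)=C)=C2C(=O)C1
F11 | step 16 | primary allylic acetate of 24 | CC(=O)OCC1=CC[C@@]2(C)[C@@H](O[Si](C)(C)C(C)(C)C)C[C@@](O)(C(C)C)[C@@H]2[C@@H](O)C1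
A1 | alternative 1 | 3,6-dimethylcyclohepta-2,5-dien-1-one | CC1=CC(=O)CC(C)=CC1
A2 | alternative 1 | isobutyraldehyde | CC(C)C=O
A3 | alternative 1 | trans-4-(1-trimethylsilylvinyl)-5-(1-hydroxy-2-methylpropyl)cycloheptenone | CC1=CC[C@@](C)(C(=C)[Si](C)(C)C)[C@@H](C(=O)C1)[C@@H](C(C)C)O
A4 | alternative 2 | thymoquinone | CC1=CC(=O)C(C(C)C)=CC1=O
A5 | alternative 2 | isoprene | CC(=C)C=C
A6 | alternative 2 | cis-decalin C6 hydroxy C5 mesylate with C8 triethylsilyl and C10 tert-butyldimethylsilyl ethers | CC1=CC[C@@]2(C)[C@@H](O[Si](C)(C)C(C)(C)C)C[C@@](O[Si](CC)(CC)CC)(C(C)C)[C@H](OS(C)(=O)=O)[C@@]2(O)C1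
A7 | alternative 2 | trans-fused C6-keto hydroazulene bis-silyl ether | CC1=CC[C@]2(C)[C@@H](C(=O)C1)[C@](O[Si](CC)(CC)CC)(C(C)C)C[C@@H]2O[Si](C)(C)C(C)(C)C
A8 | alternative 3 | 2,6-cis 2-isopropenyl-6-(tributylstannyl)tetrahydropyran fused to the silylated cyclopentane | CC(=C)[C@H]1C[C@]2(C)[C@@H]([C@H](O1)[Sn](CCCC)(CCCC)CCCC)[C@](O[Si](CC)(CC)CC)(C(C)C)C[C@@H]2O[Si](C)(C)C(C)(C)C
A9 | alternative 3 | hydroazulene C6 alcohol with C8 triethylsilyl and C10 tert-butyldimethylsilyl ethers | CC1=CC[C@]2(C)[C@@H]([C@@H](O)C1)[C@](O[Si](CC)(CC)CC)(C(C)C)C[C@@H]2O[Si](C)(C)C(C)(C)C
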